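At the time of reading, the oak flask has been followed for 6.00 h and is asked about at 30 h; the cedar run was charged with half the racemization catalyst of the oak flask.

| flask | left-handed substrate | right-handed substrate | reagent | racemization catalyst | impurity | remark | time |
|---|---|---|---|---|---|---|---|
| oak | 32 mM | 32 mM | 96 mM | 32 µM | 15 µM | the very flask that is asked about, followed so far |  |
| cedar | 32 mM | 32 mM | 96 mM | 16 µM | 15 µM | run made earlier |  |
| flask | 32 mM | 32 mM | 96.0 mM | 32 µM | 15 µM |  | 30 h |

- oak (time / h: left-handed substrate / %, right-handed substrate / %): 0.833: 50.4, 50.1; 1.50: 50.1, 48.6; 2.50: 50.7, 47.1; 3.00: 47.4, 49.5; 4.00: 47.3, 48.1; 5.00: 45.0, 48.9; 6.00: 44.4, 50.6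
- cedar (time / h: left-handed substrate / %, right-handed substrate / %): 1.00: 47.9, 50.9; 1.33: 47.9, 52.9; 2.00: 48.4, 48.8; 3.00: 47.2, 49.1; 5.00: 43.6, 50.1; 8.00: 44.6, 50.4; 12.0: 42.0, 47.5

(scatter of a reading: 1 percentage point)

- reagent is single-handed; left-handed substrate and right-handed substrate are mirror images of each other, charged as a racemate, each of them at the stated concentration
- reactions considered so far: reagent + left-handed substrate -> left-handed product; reagent + right-handed substrate -> right-handed product; left-handed substrate + racemization catalyst <-> right-handed substrate + racemization catalyst; racemization catalyst <-> dormant form; racemization catalyst + impurity -> spent catalyst; 2 racemization catalyst <-> resting dimer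
- an excess is the difference of the two amounts in percent of their sum
- an excess is below zero if the other one leads
- the handed part of reagent does not stay in what it makes, so the products of the two hands are mirror images too

1. part of the left-handed substrate and right-handed substrate charged together that has reacted at 30 h
2. excess of left-handed product over right-handed product in the product at 30 h
3. excess of right-handed substrate over left-handed substrate among what is left of the two at 30 h

Two signals stand in these readings: the total of both substrates lost, and the gap, right-handed minus left-handed. Each point of product counts once in the total and, by its hand, in the gap. While racemization stays small, the gap gained per point lost therefore reads the opening excess, E, of left-handed over right-handed product. The readings of the oak flask from 3.00 h on, summed, give a loss of 19 percentage points and a gap of 13 points, so a ratio of 69.1%. The cedar run, from 3.00 h on, gives 25 points and 20 points, so 77.3%. These two independent ways differ by 8.2 points, which is less than the 15.0% scatter of the oak ratio. Pooled, they read E as 73.8%, a selectivity factor of 6.63.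

A correction remains. As the left-handed substrate runs down, the right-handed one leads among what is left by an excess x, the substrate excess, and fresh product then carries about E minus x times one minus E squared. Since x grows roughly steadily, the collected product falls short by half of that. The give-back, points of product excess lost per point of substrate excess, is therefore half of one minus E squared: 0.228. The pooled loss per hour, carried on unchanged to 30 h, gives 28.9% reacted. The gap, taken as that reacted part times E and shared over what is left, puts x near 30.0%, and this reckoning, the text's own, commits to a product excess of 67.0%.

The forecast differs: 25% reacted (20% to 33%), a product excess of 89% (70% to 98%) and a substrate excess of 19% (7% to 29%), its high product excess resting on the ground that “The right-handed substrate barely reacts”. The product excess reckoned above lies below the forecast's range for it.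

The oak flask gives 22.9% reacted, a product excess of 61.8% and a substrate excess of 17.3%, so the forecast's product excess stands 27 points too high.

    reagent + left-handed substrate → left-handed product (k = 0.175 M⁻¹ h⁻¹)
    reagent + right-handed substrate → right-handed product (k = 0.0349 M⁻¹ h⁻¹)
    left-handed substrate + racemization catalyst ⇌ right-handed substrate + racemization catalyst, rate k3*[racemization catalyst]*[left-handed substrate] forward; the back reaction follows from the equilibrium constant (k = 386 M⁻¹ h⁻¹)
    racemization catalyst ⇌ dormant form (K = 1.18, k = 0.00731 h⁻¹)
    racemization catalyst + impurity → spent catalyst (k = 5.66 × 10⁵ M⁻¹ h⁻¹)
    2 racemization catalyst ⇌ resting dimer, settled at all times (K = 2.50 × 10⁵ M⁻¹)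

At 30 h the oak flask holds 4.39% right-handed product beside 18.6% left-handed. The same flask with 58 mM of reagent reaches a substrate excess of 10.5%, lower than the 17.3% of the oak flask. The give-back returns 1.6 points of product excess for that difference, which puts the product excess of the neighbouring flask at 63.3%. The neighbouring flask gives 63.8%.

The runs are calculated from invented constants, and the scatter is random.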